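Readings and results were generated by integration for an exercise, and the scatter is random.

The ratio 0.549 /mM, read from Wednesday's run at 20.0 min, is what I carry: the gap in the balance, meaning the charged E found neither as E nor as X, over X, per mM of G charged, the loss odds.

| flask | E | G | remark | time |
|---|---|---|---|---|
| Saturday's | 46 mM (fed, over 30 s) | 0.14 mM | run made earlier; the fed solution adds 0.20 times the starting volume |  |
| Friday's | 46 mM (fed, over 30 s) | 0.19 mM | run made earlier; the fed solution adds 0.20 times the starting volume |  |
| Wednesday's | 46 mM (fed, over 30 s) | 0.30 mM | run made earlier; the fed solution adds 0.20 times the starting volume |  |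
| summer | 46 mM (fed, over 30 s) | 0.36 mM | the fed solution adds 0.20 times the starting volume | 25 min |
| dawn | 46 mM | 0.12 mM | everything together at the start, the whole solution of E included, so that from the start the volume is larger by 0.20 times the starting volume | 25 min |

| run | time / min | X / % | E / % |
|---|---|---|---|
| Saturday's | 1.33 | 0 | 99.5 |
| Saturday's | 2.50 | 0.7 | 99.5 |
| Saturday's | 5.00 | 2.4 | 97.2 |
| Saturday's | 10.0 | 7.8 | 91.7 |
| Saturday's | 20.0 | 21.6 | 77.6 |
| Friday's | 1.50 | 0.6 | 99.4 |
| Friday's | 4.00 | 2.0 | 97.9 |
| Friday's | 8.00 | 7.2 | 92.4 |
| Friday's | 12.0 | 13.5 | 85.4 |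
| Friday's | 20.0 | 26.1 | 71.0 |
| Wednesday's | 4.00 | 3.2 | 96.7 |
| Wednesday's | 8.00 | 10.1 | 88.0 |
| Wednesday's | 10.0 | 14.9 | 83.7 |
| Wednesday's | 15.0 | 25.6 | 70.5 |
| Wednesday's | 20.0 | 35.8 | 58.3 |

(scatter of a reading: 0.3 percentage points)

- charges are per starting volume, the dose included; the dosed solution carries all of it

- the winner by amount of X, in percent of the E charged; "neither" if no more than 2 percentage points parts them (summer / dawn / neither)
- how much X is there at the end, in percent of the E charged: summer
- how much X is there at the end, in percent of the E charged: dawn

At the bench I would say that a trace of G turns E into X, so what E has lost X has gained. Saturday's run nearly allows this, since its gap at 20.0 min is 0.8 percentage points, which is 2.67 times the scatter of a reading. Wednesday's gap is 19.7 times that scatter, so the rule has stopped working there, and Friday's loss odds of 0.585 /mM stand close to Wednesday's.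

So I follow one molecule of E. It first has to leave E, and then it stands at a fork, staying X or dropping into the gap, with odds that at 20.0 min roughly scale with G between Friday's and Wednesday's runs, while Saturday's small gap reads lower, at 0.265 /mM. Wednesday's loss odds grow with time, but I keep the figure from 20.0 min for 25 min as an estimate. The logarithm of E's fall at 20.0 min also scales with G, and I extend Wednesday's value to 25 min by repeating its last step. Feeding takes 30 s, short beside 25 min, so I treat summer and dawn alike:

Exponent per mM of G: 2.43 /mM

Summer: E consumed 58.3 %, odds 0.198, so X, which is consumed over one plus odds, is 48.7 %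

Dawn: E consumed 25.3 %, odds 0.0659, so X is 23.7 %

My winner is summer, by 25 points, well past the margin.

The forecast, resting on “rate is first order in G”, names summer, with 49 % (44 % to 54 %) for summer and 25.5 % (23 % to 28 %) for dawn, which is above my dawn figure.

The flasks give 48.0 % in summer and 25.2 % in dawn, so summer wins.

    E + G → D + X (k = 0.0470 /M/s)
    E + D → X + D, rate k2*[D]*[E] (k = 3.20 /M/s)
    X + G ⇌ Z + G, rate k3*[G]*[X] forward; the back reaction follows from the equilibrium constant (K = 1.40, k = 4.90 /M/s)

The gap is Z, so my odds, the loss odds times G, are the selectivity of Z over X: at 25 min they stand at 0.223 in summer against my 0.198, and at 0.0576 in dawn against my 0.0659. Ten times the time, 250 min, still changes dawn, whose X reaches 95.0 % with E at 1.01 % and odds of 0.0421. In summer X goes from 48.0 % to 47.6 %, but E falls from 41.3 % to 0 % and Z climbs from 10.7 % to 52.4 %, which puts the odds at 1.10, still below the equilibrium constant of 1.4.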